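Z stands between E and D on the card, so the D of a flask follows from how much Z it has held and for how long.

in all of them: G 2.5 mol%; X 8.9 mol%
- ash: E 0.42 M; L 0.70 equiv; temperature 95 °C; run made earlier
- alder: E 0.66 M; L 0.70 equiv; temperature 110 °C; run made earlier
- elm: E 0.30 M; L 1.4 equiv; temperature 95 °C; run made earlier
- violet: E 0.30 M; L 0.700 equiv; temperature 120 °C; time 2.0 min
- red: E 0.30 M; L 0.700 equiv; temperature 100 °C; time 2.0 min
- green: E 0.30 M; L 0.700 equiv; at 100 °C until 40 s, from then on at 120 °C; time 2.0 min

ash run (percent of the E charged)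

| time / min | D / % | E / % |
|---|---|---|
| 0.667 | 0.2 | 94.6 |
| 1.33 | 4.9 | 90.6 |
| 2.50 | 9.1 | 83.0 |
| 3.00 | 10.1 | 78.6 |
| 5.00 | 21.8 | 70.9 |

alder run (percent of the E charged)

| time / s | D / % | E / % |
|---|---|---|
| 15.0 | 2.2 | 91.9 |
| 25.0 | 4.7 | 85.4 |
| 40.0 | 11.6 | 80.5 |
| 60.0 | 17.5 | 71.2 |
| 90.0 | 25.1 | 59.2 |
| 120 | 33.2 | 54.6 |

elm run (percent of the E charged)

| time / min | D / % | E / % |
|---|---|---|
| 0.500 | 0 | 96.2 |
| 1.00 | 3.5 | 93.0 |
| 2.50 | 7.3 | 86.1 |
| 5.00 | 19.1 | 74.4 |

(readings scatter by 1 percentage point)

1. the best flask by amount of D, in percent of the E charged; "all alike" if 1.5 percentage points covers them all (violet / red / green / all alike)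
2. amount of D at the end, in percent of the E charged, violet
3. amount of D at the end, in percent of the E charged, red
4. amount of D at the end, in percent of the E charged, green

I replace the curve by its mean. My yardstick is the hold time, a pseudo-first-order time: the mean stock of Z, read as E lost minus D, divided by the mean rate of D. If X stays mostly free, D forms in proportion to X, L and Z. X and L are charged as fixed fractions of E, so the hold time should go as one over the square of the E molarity and one over the equivalents of L.

| run | temperature | hold time | brought to 0.30 M, 0.700 equiv |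
|---|---|---|---|
| ash | 95 °C | 1.66 min | 3.25 min |
| alder | 110 °C | 0.632 min | 3.06 min |
| elm | 95 °C | 1.34 min | 2.67 min |

Ash and alder read alike across their temperatures, so I use one value for violet, red and green, taken from alder, the hottest of the runs. That value, 3.06 min, is the hold time at the charge of these flasks.

Next comes the loss of E. Elm gives 0.0591 /min at 95 °C. Alder gives 0.204 /min, scaled by the root of the E charge, on my guess that G pairs up as Q. Stretching the logarithm with temperature gives 0.0894 /min at 100 °C and 0.466 /min at 120 °C. So E lost by the end is 60.6% in violet, 16.4% in red and 49.4% in green.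

If the mean stock of Z is half the loss, violet makes 19.8%. That is the weak link: the stock of Z also loses what turns into D. Solving a steady loss against the hold time shrinks each figure by the factor 0.813. I commit to 16.1% in violet, 10.3% in green and 4.35% in red.

The forecast names violet, with 26% (19% to 40%) in violet, 8.5% (6% to 11.5%) in red and 20% (14% to 31%) in green, where it says “Green fills J at the jump”. My violet is lower than its figure, and so are my red and green.

The flask gives violet as best, with 21.0% in violet, 5.92% in red and 14.5% in green.

    2 G ⇌ Q (K = 100 /M, k = 1.80 /M/s, Ea = 51.0 kJ/mol, ΔH = −34.0 kJ/mol)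
    X + Z ⇌ J (K = 0.650 /M, k = 1.70 /M/s, Ea = 46.0 kJ/mol, ΔH = −55.0 kJ/mol)
    L + J → X + D (k = 2.60 /M/s, Ea = 71.0 kJ/mol)
    E + G → G + Z (k = 0.320 /M/s, Ea = 77.0 kJ/mol)
    (constants at 100 °C)

Violet holds Z at 21.2% after 1.00 min and 27.8% after 2.00 min, which makes its hold time 1.67 min, shorter than 3.06 min. A neighbour of violet has 2.2 mol% of X, so I stretch the hold time to 6.75 min. Its Z ends at 41.4%; half of that as the mean stock gives 6.14% of D, and the neighbour stands at 7.54%.

(Readings and results were generated by integration on assumed constants; the scatter is artificial.)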